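4 questions stood for this flask, and I took the solid first.

| flask | solid substrate | reagent | remark | time |
|---|---|---|---|---|
| ochre | 5.0 × 10⁻⁴ M | 2.8 equiv | run made earlier |  |
| amber | 5.0 × 10⁻⁴ M | 4.4 equiv | run made earlier |  |
| grey | 2.5 × 10⁻⁴ M | 2 equiv | run made earlier |  |
| flask | 5.0 × 10⁻⁴ M | 2.00 equiv |  | 2.0 min |

| run | time / s | solid substrate / % | mono adduct / % | bis adduct / % |
|---|---|---|---|---|
| ochre | 10.0 | 99 | 4 | 0 |
| ochre | 12.0 | 97 | 0 | 0 |
| ochre | 20.0 | 99 | 1 | 0 |
| ochre | 25.0 | 98 | 0 | 0 |
| ochre | 40.0 | 96 | 1 | 1 |
| ochre | 60.0 | 92 | 1 | 2 |
| ochre | 90.0 | 90 | 3 | 1 |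
| amber | 15.0 | 97 | 2 | 0 |
| amber | 30.0 | 99 | 0 | 1 |
| amber | 40.0 | 95 | 1 | 1 |
| amber | 60.0 | 91 | 2 | 1 |
| amber | 80.0 | 88 | 2 | 2 |
| amber | 90.0 | 90 | 3 | 2 |
| grey | 10.0 | 97 | 0 | 0 |
| grey | 25.0 | 94 | 0 | 0 |
| grey | 40.0 | 92 | 2 | 2 |
| grey | 60.0 | 89 | 4 | 0 |
| grey | 90.0 | 89 | 4 | 0 |

(standard deviation of a reading: 1.5 percentage points)

* the solid substrate standing at 2.0 min, as a percentage of the solid substrate charged (only what is still solid)
* the mono adduct standing at 2.0 min, as a percentage of the solid substrate charged
* the bis adduct standing at 2.0 min, as a percentage of the solid substrate charged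
* the tris adduct standing at 2.0 min, as a percentage of the solid substrate charged

- as a solid, counted per litre of solution: solid substrate
- what may be going on: starting material + reagent -> mono adduct; reagent + mono adduct -> bis adduct; reagent + bis adduct -> tris adduct; reagent + tris adduct -> tetra adduct; solid substrate <-> starting material
- at the start none of the solid substrate is in solution

I read the tables column against column. At 90.0 s the ochre run held 90 % of its solid and the amber run 90 %, although amber had 1.57 times the reagent. So I treated the solid's fall as unaffected by reagent across those charges, and I read the flask from these two runs, though its 2.00 equiv lies below both. The grey run had a different charge of solid, so I set it aside.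

The earliest rows sit within the scatter of 1.5 percentage points, so I began at 40.0 s, where the two runs averaged 95.5 %. From there to 90.0 s the average fell by 5.5 points. That gave the steady loss, the fraction of the charge leaving the solid per minute, 0.0660 /min. It is a reading, and a rough one, for each reading in it carries the scatter. A constant rate integrates to a straight line: the solid at any later time is its fraction at 90.0 s less the steady loss times the time since. My own reckoning for 2.0 min was therefore 86.7 %.

The forecast gave 87 % solid, 4 % mono adduct, 2 % bis adduct and 0.5 % tris adduct, holding that “reagent level has little effect on the solid's disappearance”.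

The flask gave 88.7 %, 4.69 %, 1.69 % and 2.53 %, each within its margin of the forecast.

    starting material + reagent → mono adduct (k = 45.0 /M/s)
    reagent + mono adduct → bis adduct (k = 15.0 /M/s)
    reagent + bis adduct → tris adduct (k = 34.0 /M/s)
    reagent + tris adduct → tetra adduct (k = 4.60 /M/s)
    solid substrate ⇌ starting material, rate k5*(cs5 - [starting material]) while solid is left; crystals form when [starting material] > cs5 (solubility = 0.0190 mM, k = 0.0470 /s)

At 0.895 min this flask made starting material 1.02 times as fast as it used it up, with a half-life by reaction with the reagent of 0.26 min. The starting material, a small pool in near steady state, stood at 1.96 % at 1.00 min and 2.02 % at 2.00 min, while the solid in this flask fell at 0.0512 /min between those times, slower than the steady loss of 0.0660 /min. Carried on from 88.7 % with that steady loss, the line gave 82.1 % at 3.0 min, and the same flask read then held 83.7 %.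

The readings were generated by integration on assumed constants; the scatter is artificial.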